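**Retrosynthetic overview**

1. Locants: main chain C1 (butenolide C=O) to C19 (terminal CMe2 carbon); C15 is the α-carbon and C17 the stereocentre of the γ-lactone. The last disconnection is the exocyclic C14=C15 alkene, made by Wittig reaction of an ester-stabilised lactone ylide with a C1–C14 trienal.
2. Key disconnection: the C5–C6 single bond in the middle of the triene. It is made by one-pot syn-methylalumination of the terminal alkyne C6≡C7 of a simple C10 enynol and palladium-catalysed coupling of the resulting alkenylalane with (E)-4-(2-iodovinyl)furan-2(5H)-one. The same operation installs the C7 methyl group and the (E) geometry of C6=C7.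
3. Enabling feature: C7 is a methyl-branched sp2 carbon next to the unbranched C6–H, which is the signature of syn Me–Al addition to a terminal alkyne. C5 ends the C4=C5 alkene that is conjugated to the butenolide ring (ring O, C1, C2, C3 and the OCH2 carbon), so a C5–I bond is an electron-poor, fast partner for oxidative addition.
4. The (E)-C10=C11 alkene comes from a Johnson–Claisen rearrangement; C17 comes unchanged from the chiral pool, (S)-5-(hydroxymethyl)dihydrofuran-2(3H)-one.
5. Ring order: no ring is formed in the route. The butenolide ring (from 4-bromofuran-2(5H)-one) and the γ-lactone ring (from the chiral-pool lactone) are both carried in intact.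

Key step: step 7

Remark: the target is read as the (17S), all-(E) isomer; pent-4-yn-1-ol, 4-bromofuran-2(5H)-one and (S)-5-(hydroxymethyl)dihydrofuran-2(3H)-one are taken as commercially available.

**Route**

Step 1
Reactants: 1 pent-4-yn-1-ol
Product: 2 pent-4-ynal
Conditions: (COCl)2, DMSO, CH2Cl2, −78 °C; Et3N, −78 → 0 °C; used as a solution
Reagents that add atoms: none
Why: Swern oxidation stops at the aldehyde and leaves the terminal alkyne untouched, and the volatile aldehyde is carried on without isolation.

Step 2
Reactants: 2 pent-4-ynal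
Product: 3 rac-2-methylhept-1-en-6-yn-3-ol
Conditions: CH2=C(CH3)MgBr (1.1 equiv), THF, −78 → 0 °C; sat. aq. NH4Cl
Reagents that add atoms: isopropenylmagnesium bromide, CC(=C)[Mg]Br
Why: Grignard 1,2-addition to the aldehyde is much faster at −78 °C than deprotonation of the alkyne C–H, and the racemic carbinol centre is of no consequence because step 3 destroys it.

Step 3
Reactants: 3 rac-2-methylhept-1-en-6-yn-3-ol
Product: 5 ethyl (E)-4-methylnon-4-en-8-ynoate, via ketene acetal 4 (not isolated)
Conditions: CH3C(OEt)3 (6 equiv), EtCO2H (5 mol%), 140 °C, EtOH distilled off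
Reagents that add atoms: triethyl orthoacetate, CC(OCC)(OCC)OCC
Why: In this Johnson–Claisen rearrangement the chair transition state of ketene acetal 4 places the CH2CH2C≡CH chain pseudo-equatorial, which should give the (E)-trisubstituted alkene (C10=C11 of the target) with high selectivity.

Step 4
Reactants: 5 ethyl (E)-4-methylnon-4-en-8-ynoate
Product: 6 (E)-4-methylnon-4-en-8-yn-1-ol
Conditions: LiAlH4, Et2O, 0 °C; H2O/aq. NaOH work-up
Reagents that add atoms: none
Why: Hydride reduction of the ester to the primary alcohol should be clean because the isolated alkene and the terminal alkyne are inert to LiAlH4 at 0 °C.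

Step 5
Reactants: 7 4-bromofuran-2(5H)-one
Product: 8 (E)-4-[2-(tributylstannyl)ethenyl]furan-2(5H)-one
Conditions: (E)-Bu3SnCH=CHSnBu3 (2.5 equiv), Pd(PPh3)4 (5 mol%), toluene, 90 °C
Reagents that add atoms: (E)-1,2-bis(tributylstannyl)ethene, CCCC[Sn](CCCC)(CCCC)/C=C/[Sn](CCCC)(CCCC)CCCC
Why: Stille coupling at the activated C–Br bond of the β-bromobutenolide should stop at mono-coupling with retention of (E) geometry, because the excess electron-rich distannane transmetalates faster than the electron-poor product stannane.

Step 6
Reactants: 8 (E)-4-[2-(tributylstannyl)ethenyl]furan-2(5H)-one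
Product: 9 (E)-4-(2-iodoethenyl)furan-2(5H)-one
Conditions: I2 (1.05 equiv), CH2Cl2, 0 °C, dark; aq. Na2S2O3, then aq. KF
Reagents that add atoms: iodine, II
Why: Iododestannylation is an ipso substitution of tin by iodine that proceeds with retention of alkene geometry.

Step 7
Reactants: 6 (E)-4-methylnon-4-en-8-yn-1-ol; 9 (E)-4-(2-iodoethenyl)furan-2(5H)-one
Product: 11 4-[(1E,3E,7E)-11-hydroxy-4,8-dimethylundeca-1,3,7-trien-1-yl]furan-2(5H)-one, via alkenylalane 10 (not isolated)
Conditions: AlMe3 (3.5 equiv), Cp2ZrCl2 (0.25 equiv), CH2Cl2, 0 °C → rt; volatiles removed in vacuo; then 9 (0.85 equiv), ZnCl2 (0.5 equiv), Pd(PPh3)4 (5 mol%), THF, 0 °C → rt, dark; aq. potassium sodium tartrate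
Reagents that add atoms: trimethylaluminium, C[Al](C)C
Why: Cp2ZrCl2 and AlMe3 form a methylzirconocene species that adds Me–metal syn across the terminal C6≡C7 alkyne (methyl to the internal carbon C7, metal to the terminal carbon C6) and passes the alkenyl group to aluminium to give the (E)-alkenylalane 10, the hydroxyl being masked in the flask as its dimethylaluminium alkoxide; zerovalent palladium then inserts into the C5–I bond of 9, the alkenyl group is relayed from Al through Zn to Pd, and reductive elimination forms the C5–C6 bond with retention at both alkenes. The closest known reaction type is the one-pot zirconium-catalysed methylalumination of a terminal alkyne followed by palladium-catalysed alkenyl–alkenyl Negishi coupling, as used for isoprenoid polyenes. No ring is closed and no stereocentre is formed; the step instead sets the C7 methyl group, the (E) geometry of C6=C7 through syn addition, and the complete (4E,6E)-diene conjugated to the butenolide in one operation. The selectivities needed are regiochemistry of methyl delivery (secured by the unbranched terminal alkyne, which takes the metal at its unhindered terminus), chemoselectivity for the alkyne over the trisubstituted alkene (unactivated trisubstituted alkenes are not carbometalated), and alkenyl-over-methyl transfer to palladium (sp2 groups transmetalate faster, and excess AlMe3 is removed before the coupling). The butenolide of 9 meets only a weakly basic, weakly nucleophilic alane in THF, and oxidative addition into its electron-poor alkenyl C–I bond should be fast at room temperature.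

Step 8
Reactants: 11 4-[(1E,3E,7E)-11-hydroxy-4,8-dimethylundeca-1,3,7-trien-1-yl]furan-2(5H)-one
Product: 12 (4E,8E,10E)-4,8-dimethyl-11-(5-oxo-2,5-dihydrofuran-3-yl)undeca-4,8,10-trienal
Conditions: DMP (1.2 equiv), CH2Cl2, 0 °C → rt, dark
Reagents that add atoms: none
Why: Dess–Martin oxidation converts the primary alcohol to the aldehyde under neutral conditions that should leave the triene and the butenolide untouched.

Step 9
Reactants: 13 (S)-5-(hydroxymethyl)dihydrofuran-2(3H)-one
Product: 14 (S)-5-oxotetrahydrofuran-2-carbaldehyde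
Conditions: DMP (1.2 equiv), CH2Cl2, 0 °C → rt; non-aqueous filtration, used crude
Reagents that add atoms: none
Why: Dess–Martin oxidation is non-basic and should not epimerise the α-acyloxy aldehyde, so the (S) centre (C17 of the target) is carried over from the chiral pool.

Step 10
Reactants: 14 (S)-5-oxotetrahydrofuran-2-carbaldehyde
Product: 15 (5S)-5-(2-methylprop-1-en-1-yl)dihydrofuran-2(3H)-one
Conditions: (CH3)2CHPPh3I, n-BuLi, THF, 0 °C; then 14, −78 °C → rt
Reagents that add atoms: isopropyltriphenylphosphonium iodide, CC(C)[P+](c1ccccc1)(c1ccccc1)c1ccccc1.[I-]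
Why: Wittig olefination with the non-stabilised isopropylidene ylide at −78 °C should be faster than enolisation of the aldehyde or attack on the lactone, so the (S) centre is retained, and no alkene geometry arises because both new substituents are methyl.

Step 11
Reactants: 15 (5S)-5-(2-methylprop-1-en-1-yl)dihydrofuran-2(3H)-one
Product: 18 (5S)-3-bromo-5-(2-methylprop-1-en-1-yl)dihydrofuran-2(3H)-one as a mixture of C3 epimers, via lithium enolate 16 (not isolated), via silyl ketene acetal 17 (not isolated)
Conditions: LiN(i-Pr)2 (1.1 equiv), THF, −78 °C; Me3SiCl; then NBS, −78 → −40 °C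
Reagents that add atoms: N-bromosuccinimide, BrN1C(=O)CCC1=O
Why: α-Bromination of the lactone through its silyl ketene acetal should be chemoselective because the ketene acetal is far more nucleophilic than the trisubstituted alkene, and the C3 epimer ratio is irrelevant since C3 becomes sp2 in the next step.

Step 12
Reactants: 18 (5S)-3-bromo-5-(2-methylprop-1-en-1-yl)dihydrofuran-2(3H)-one
Product: 20 (5S)-5-(2-methylprop-1-en-1-yl)-3-(triphenylphosphoranylidene)dihydrofuran-2(3H)-one, via phosphonium bromide 19 (not isolated)
Conditions: PPh3 (1.2 equiv), MeCN, 70 °C; then 2 M aq. NaOH, CH2Cl2, 0 °C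
Reagents that add atoms: triphenylphosphine, c1ccc(cc1)P(c1ccccc1)c1ccccc1
Why: SN2 quaternisation of PPh3 by the α-bromo lactone followed by deprotonation should give the ester-stabilised phosphorane, a reagent class that is isolable and stable to water.

Step 13
Reactants: 20 (5S)-5-(2-methylprop-1-en-1-yl)-3-(triphenylphosphoranylidene)dihydrofuran-2(3H)-one; 12 (4E,8E,10E)-4,8-dimethyl-11-(5-oxo-2,5-dihydrofuran-3-yl)undeca-4,8,10-trienal
Product: 21 4-[(1E,3E,7E,11E)-4,8-dimethyl-11-[(5S)-5-(2-methylprop-1-en-1-yl)-2-oxodihydrofuran-3(2H)-ylidene]undeca-1,3,7-trien-1-yl]furan-2(5H)-one (target, CNP0187251.1)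
Conditions: CH2Cl2, 40 °C, dark
Reagents that add atoms: none
Why: Wittig olefination with an ester-stabilised α,α-disubstituted ylide is neutral, should react only at the aldehyde, and should give the (E)-alkylidene lactone (chain trans to the lactone C=O) as stabilised ylides do.

**Compound list**

1 | pent-4-yn-1-ol | OCCCC#C | starting material
2 | pent-4-ynal | O=CCCC#C | intermediate
3 | rac-2-methylhept-1-en-6-yn-3-ol | C=C(C)C(O)CCC#C | intermediate
4 | 3-[(1-ethoxyethenyl)oxy]-2-methylhept-1-en-6-yne (ketene acetal, not isolated) | C=C(OCC)OC(CCC#C)C(C)=C | intermediate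
5 | ethyl (E)-4-methylnon-4-en-8-ynoate | CCOC(=O)CC/C(C)=C/CCC#C | intermediate
6 | (E)-4-methylnon-4-en-8-yn-1-ol | OCCC/C(C)=C/CCC#C | intermediate
7 | 4-bromofuran-2(5H)-one | BrC1=CC(=O)OC1 | starting material
8 | (E)-4-[2-(tributylstannyl)ethenyl]furan-2(5H)-one | CCCC[Sn](CCCC)(CCCC)/C=C/C1=CC(=O)OC1 | intermediate
9 | (E)-4-(2-iodoethenyl)furan-2(5H)-one | I/C=C/C1=CC(=O)OC1 | intermediate
10 | dimethylaluminium alkoxide of the (1E,5E)-2,6-dimethyl-9-oxynona-1,5-dien-1-yl(dimethyl)alane (not isolated) | C[Al](C)OCCC/C(C)=C/CC/C(C)=C/[Al](C)C | intermediate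
11 | 4-[(1E,3E,7E)-11-hydroxy-4,8-dimethylundeca-1,3,7-trien-1-yl]furan-2(5H)-one | OCCC/C(C)=C/CC/C(C)=C/C=C/C1=CC(=O)OC1 | intermediate
12 | (4E,8E,10E)-4,8-dimethyl-11-(5-oxo-2,5-dihydrofuran-3-yl)undeca-4,8,10-trienal | O=CCC/C(C)=C/CC/C(C)=C/C=C/C1=CC(=O)OC1 | intermediate
13 | (S)-5-(hydroxymethyl)dihydrofuran-2(3H)-one | OC[C@@H]1CCC(=O)O1 | starting material
14 | (S)-5-oxotetrahydrofuran-2-carbaldehyde | O=C[C@@H]1CCC(=O)O1 | intermediate
15 | (5S)-5-(2-methylprop-1-en-1-yl)dihydrofuran-2(3H)-one | CC(C)=C[C@@H]1CCC(=O)O1 | intermediate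
16 | lithium enolate of 15 (not isolated) | CC(C)=C[C@@H]1CC=C(O[Li])O1 | intermediate
17 | trimethylsilyl ketene acetal of 15 (not isolated) | CC(C)=C[C@@H]1CC=C(O[Si](C)(C)C)O1 | intermediate
18 | (5S)-3-bromo-5-(2-methylprop-1-en-1-yl)dihydrofuran-2(3H)-one (C3 epimers) | CC(C)=C[C@@H]1CC(Br)C(=O)O1 | intermediate
19 | [(5S)-5-(2-methylprop-1-en-1-yl)-2-oxotetrahydrofuran-3-yl]triphenylphosphonium bromide (not isolated) | CC(C)=C[C@@H]1CC([P+](c2ccccc2)(c2ccccc2)c2ccccc2)C(=O)O1.[Br-] | intermediate
20 | (5S)-5-(2-methylprop-1-en-1-yl)-3-(triphenylphosphoranylidene)dihydrofuran-2(3H)-one | CC(C)=C[C@@H]1CC(=P(c2ccccc2)(c2ccccc2)c2ccccc2)C(=O)O1 | intermediate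
21 | 4-[(1E,3E,7E,11E)-4,8-dimethyl-11-[(5S)-5-(2-methylprop-1-en-1-yl)-2-oxodihydrofuran-3(2H)-ylidene]undeca-1,3,7-trien-1-yl]furan-2(5H)-one | CC(C)=C[C@@H]1C/C(=C\CC/C(C)=C/CC/C(C)=C/C=C/C2=CC(=O)OC2)C(=O)O1 | target

**Step count**

Total steps: 13. Longest linear sequence: 7 steps (steps 1, 2, 3, 4, 7, 8, 13).

**Steps most likely to fail**

Step 7. The methylalumination may be incomplete or not fully regioselective. The alkenyl transfer from aluminium to palladium may also be slow enough for methyl transfer, homocoupling or Lewis-acid-induced decomposition of the iodovinyl butenolide to compete. The fallback sets out from 6 and comes back at 11. The methylalumination is run on its own (AlMe3, Cp2ZrCl2, CH2Cl2) and alane 10 is quenched with I2 in THF at −30 °C to give (4E,8E)-9-iodo-4,8-dimethylnona-4,8-dien-1-ol F1. F1 is purified free of its regioisomer and joined to stannane 8 by a Stille coupling (Pd2(dba)3, AsPh3, CuI, NMP, rt), which forms the same C5–C6 bond with the polarity reversed and makes step 6 unnecessary.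

Step 12. Substitution at the hindered secondary carbon may be slow. Triphenylphosphine may instead attack bromine, which returns the debrominated lactone, and the base treatment may cause dehydrobromination. The fallback sets out from 15 and comes back at 21, bypassing steps 11 to 13. Treatment of 15 with LiN(i-Pr)2 (2.2 equiv) and ClP(O)(OEt)2 in THF (−78 °C → rt) gives diethyl (5S)-5-(2-methylprop-1-en-1-yl)-4,5-dihydrofuran-2-yl phosphate F2. Under the excess base F2 undergoes oxygen-to-carbon 1,3-phosphorus migration to diethyl [(5S)-5-(2-methylprop-1-en-1-yl)-2-oxotetrahydrofuran-3-yl]phosphonate F3. A Horner–Wadsworth–Emmons reaction of F3 with aldehyde 12 (LiCl, DBU, MeCN, 0 °C → rt) should give 21 with the (E) isomer favoured, the (Z) isomer being removed by chromatography.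

Step 10. The basic ylide may enolise the α-acyloxy aldehyde and erode the configuration at C17, or conversion may suffer from hydrate formation and ylide attack at the lactone carbonyl. The fallback sets out from 14 and comes back at 15 without any basic reagent. Nozaki–Hiyama–Kishi addition of 2-bromopropene (CrCl2, NiCl2 cat., DMF, rt) gives (5S)-5-(1-hydroxy-2-methylprop-2-en-1-yl)dihydrofuran-2(3H)-one F4 as a carbinol epimer mixture. Mitsunobu reaction with 2-nitrobenzenesulfonylhydrazide (PPh3, diethyl azodicarboxylate, THF, −30 °C) gives the N-allylic N-(2-nitrobenzenesulfonyl)hydrazine F5. On warming to rt F5 loses the sulfinic acid to give the monoalkyl diazene F6, and sigmatropic loss of N2 with transposition of the alkene delivers 15.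

**Further compounds**

F1 | step 7 | (4E,8E)-9-iodo-4,8-dimethylnona-4,8-dien-1-ol | OCCC/C(C)=C/CC/C(C)=C/I
F2 | step 12 | diethyl (5S)-5-(2-methylprop-1-en-1-yl)-4,5-dihydrofuran-2-yl phosphate | CC(C)=C[C@@H]1CC=C(OP(=O)(OCC)OCC)O1
F3 | step 12 | diethyl [(5S)-5-(2-methylprop-1-en-1-yl)-2-oxotetrahydrofuran-3-yl]phosphonate | CC(C)=C[C@@H]1CC(P(=O)(OCC)OCC)C(=O)O1
F4 | step 10 | (5S)-5-(1-hydroxy-2-methylprop-2-en-1-yl)dihydrofuran-2(3H)-one | C=C(C)C(O)[C@@H]1CCC(=O)O1
F5 | step 10 | N-[2-methyl-1-[(2S)-5-oxotetrahydrofuran-2-yl]prop-2-en-1-yl]-2-nitrobenzenesulfonohydrazide | C=C(C)C(N(N)S(=O)(=O)c1ccccc1[N+](=O)[O-])[C@@H]2CCC(=O)O2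
F6 | step 10 | (5S)-5-(1-diazenyl-2-methylprop-2-en-1-yl)dihydrofuran-2(3H)-one | C=C(C)C(N=N)[C@@H]1CCC(=O)O1
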